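All runs are calculated for an exercise; the scatter is artificial.

At late times the delta run's readings no longer move: target reads 48.3 % at 0.625 d and 47.9 % at 4.00 d. So when you repeat these flasks, follow the rate at which target forms against the rate of other capture product while substrate reacts.

| flask | substrate | first nucleophile | second nucleophile | temperature | remark | time |
|---|---|---|---|---|---|---|
| delta | 37 mM | 22.2 mM | 92.5 mM | 105 °C | run made earlier |  |
| beta | 25 mM | 22.2 mM | 92.5 mM | 116 °C | run made earlier |  |
| gamma | 56 mM | 22.2 mM | 92.5 mM | 105 °C | run made earlier |  |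
| zeta | 37 mM | 22.2 mM | 180 mM | 116 °C | run made earlier |  |
| Thursday's | 37 mM (fed, over 2.5 d) | 22.2 mM | 92.5 mM |  | the addition at 80 °C, then warmed to 110 °C; the feed brings no volume worth counting | 6.0 d |
| Saturday's | 37 mM | 22.2 mM | 92.5 mM |  | everything together at the start at 80 °C, warmed to 110 °C at 2.5 d | 6.0 d |
| Wednesday's | 37 mM | 22.2 mM (fed, over 2.5 d) | 92.5 mM | 110 °C | all else is in the flask from the start; the feed brings no volume worth counting | 6.0 d |
| Monday's | 37 mM | 22.2 mM | 92.5 mM | 110 °C | everything together at the start | 6.0 d |

| run | time / d | target / % | other capture product / % | substrate / % |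
|---|---|---|---|---|
| delta | 0.250 | 47.4 | 45.1 | 2.6 |
| delta | 0.625 | 48.3 | 47.9 | 0 |
| delta | 1.25 | 47.7 | 47.5 | 0 |
| delta | 2.08 | 48.1 | 47.0 | 0 |
| delta | 3.00 | 48.9 | 47.5 | 0 |
| delta | 4.00 | 47.9 | 48.7 | 0.4 |
| beta | 0.833 | 50.2 | 46.3 | 0.3 |
| beta | 1.67 | 48.9 | 45.1 | 0.1 |
| beta | 2.50 | 49.9 | 44.6 | 0.7 |
| beta | 3.00 | 50.2 | 45.1 | 0 |
| beta | 4.00 | 48.9 | 45.7 | 0.1 |
| beta | 5.00 | 49.5 | 45.6 | 0 |
| gamma | 0.833 | 37.0 | 56.6 | 0 |
| gamma | 1.67 | 37.2 | 56.7 | 0.1 |
| gamma | 2.50 | 37.9 | 57.5 | 0 |
| gamma | 3.00 | 37.8 | 56.7 | 0 |
| gamma | 4.00 | 37.5 | 57.2 | 0.6 |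
| gamma | 5.00 | 36.9 | 56.7 | 0 |
| zeta | 0.417 | 34.9 | 61.2 | 0.1 |
| zeta | 0.833 | 35.0 | 61.4 | 0 |
| zeta | 1.25 | 34.3 | 62.0 | 0 |
| zeta | 2.50 | 34.4 | 62.2 | 0.1 |
| zeta | 5.00 | 33.7 | 62.0 | 0 |

(each reading ± 0.5 percentage points)

- the flask that comes out highest in share of target in target plus other capture product, or "all alike" when all lie within 1.5 percentage points (Thursday's / Saturday's / Wednesday's / Monday's / all alike)
- share of target in target plus other capture product at the end, Thursday's
- share of target in target plus other capture product at the end, Saturday's
- share of target in target plus other capture product at the end, Wednesday's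
- share of target in target plus other capture product at the end, Monday's

- on the list of suspects stand: substrate -> intermediate; second nucleophile + intermediate -> other capture product; intermediate -> solvolysis product; first nucleophile <-> dormant form; first nucleophile -> decomposed reagent; first nucleophile + intermediate -> target

Read the suspects as one intermediate shared by two nucleophiles. Target then forms against other capture product in the ratio r[first nucleophile]/[second nucleophile], and if each product takes its own nucleophile and neither nucleophile goes anywhere else, the fraction left of the first equals the fraction left of the second raised to r, which makes the r below an apparent one, since the dormant form and decomposed reagent stand on the list too. The last readings give r as 7.39 at 105 °C in the delta run and 6.20 at 116 °C in the beta run. In the delta run, therefore, target starts at 1.77 times the rate of other capture product, but by the last reading the part of the first nucleophile's charge not taken up as target reads 0.202, and free first nucleophile is that part less whatever sits in the dormant form and decomposed reagent, while the part of the second nucleophile's charge not taken up reads 0.805; the accumulated share reads 49.6 %.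

Taking ln r as straight in temperature, the selectivity factor of target over other capture product at 110 °C is 6.82, and at 80 °C it is 11.0. With the same 0.805, I reckon Monday's at 47.9 %, Saturday's at 56.4 % if its substrate reacts cold, and Thursday's between them. For Wednesday's, the delta run's first substrate reading gives a half-life of 1.14 h at 105 °C, and I take that as too long a figure for the hotter 110 °C; in that time the feed brings 0.422 mM, so I expect the share to lie below 3.02 %.

The forecast names Saturday's, with 52 % for Thursday's, 55 % for Saturday's, 3 % for Wednesday's and 49 % for Monday's, and it takes r “by a long extrapolation, about 13 at 80 °C” where I have 11.0.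

Saturday's comes out highest at 55.6 %, followed by Thursday's at 50.7 %, Monday's at 49.0 % and Wednesday's at 2.22 %.

    substrate → intermediate (k = 2.60 × 10⁻⁴ s⁻¹, Ea = 117 kJ mol⁻¹)
    second nucleophile + intermediate → other capture product (k = 0.0910 M⁻¹ s⁻¹, Ea = 83.0 kJ mol⁻¹)
    intermediate → solvolysis product (k = 7.90 × 10⁻⁴ s⁻¹, Ea = 106 kJ mol⁻¹)
    first nucleophile ⇌ dormant form (K = 2.90, k = 1.40 × 10⁻⁵ s⁻¹, Ea = 116 kJ mol⁻¹, ΔH = 10.0 kJ mol⁻¹)
    first nucleophile → decomposed reagent (k = 3.20 × 10⁻⁶ s⁻¹, Ea = 119 kJ mol⁻¹)
    first nucleophile + intermediate → target (k = 0.720 M⁻¹ s⁻¹, Ea = 56.0 kJ mol⁻¹)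
    (constants at 110 °C)

In Wednesday's, the step from substrate to intermediate had 100 % of its turnover behind it by 1.20 d, and half of the capture by second nucleophile was done by 0.753 h, when the feed had brought 0.278 mM of first nucleophile, so 6.82 against the charged 92.5 mM gives 2.01 % beside the 2.22 % found. With that same feed, the neighbour flask holding 23 mM of second nucleophile reckons at 7.62 %, and it ended at 6.75 %.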